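Conventions and one assumption: locants follow the target throughout (C1 quaternary carbinol, C2 CHCl, C3=C4, C5 CHOH, C6 CHOBz, C7 the exocyclic CH2), and "upper face" means the face of C7. The benzoate dioxygenase diol is assumed to be the (1S,6R) enantiomer, which is the one whose C1 and C6 match the target.

## Analysis of the target

The target, [(1R,2R,5S,6R)-6-(benzoyloxy)-2-chloro-1,5-dihydroxycyclohex-3-en-1-yl]methyl benzoate, is a single cyclohex-3-ene ring in which every sp3 ring carbon (C1, C2, C5, C6) is stereogenic. C1 is a fully substituted carbinol carrying the benzoyloxymethyl carbon C7, C2 is a secondary allylic chloride, C5 a free secondary allylic alcohol and C6 a secondary benzoate. The C1 hydroxyl and the C6 benzoate are cis on the lower face, whereas C7, the C2 chlorine and the C5 hydroxyl sit together on the upper face. Chlorine is therefore anti to the neighbouring tertiary hydroxyl, and the C5 hydroxyl is trans to the C6 benzoate. The C1–OH/C2–Cl pair is a trans chlorohydrin that would close to an oxirane with base, the allylic chloride can ionise or undergo SN2′ displacement, and the C6 benzoate can migrate to the adjacent O5. The difficulties are a hindered C–Cl bond of defined configuration next to a quaternary carbinol, and four oxygens that must end as two benzoates (O7, O6) and two free hydroxyls (O1, O5). The strategy rests on two features. First, C2–Cl and C5–OH are 1,4-cis across the C3=C4 alkene on the face of C7, and C7 and O5 are 1,3-related across C6, so a C7 carboxylate can reach C5 through a five-membered lactone. Second, the C1/C6 cis-diol with C7 on the opposite face is exactly the pattern of the microbial ipso,ortho-dihydrodiol of benzoic acid, which already holds all seven skeletal carbons.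

## Retrosynthetic reasoning

12 ⇒ 11 (O5–Si). The free C5 hydroxyl is unveiled last. It is the hydroxyl next to the C6 benzoate, and releasing it under non-basic fluoride conditions at the very end avoids acyl migration and closure of the chlorohydrin. The forward step only has to cleave a silyl ether without generating an alkoxide.

11 ⇒ 10 + 7 (C6 acyl–O bond). With O5 capped, diol 10 has only a secondary (C6) and a tertiary (C1) hydroxyl, and acylation with benzoyl chloride 7 can only occur at C6. Cutting here rather than earlier means the second benzoate never has to survive hydride or aqueous acid.

10 ⇒ 9 (the isopropylidene ketal on O1/O6). The ketal is kept as long as possible because it masks the tertiary C1 hydroxyl, which sits anti to the C2 chlorine and would otherwise be free during the hydride and base-mediated steps. The forward step has to hydrolyse a ketal while leaving a silyl ether, a benzoate and an allylic chloride intact. This dictates a robust silyl group in 9.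

9 ⇒ 8 ⇒ 6 + 7 (O5–Si, then the C7 acyl–O bond). Diol 6 has a primary (C7) and a secondary allylic (C5) hydroxyl. The primary one is acylated first with 7 and the remaining secondary one is then silylated, so the two oxygens are told apart by their intrinsic reactivity.

6 ⇒ 5 (reconnection of C7 and O5 as a lactone). Both hydroxyls of 6 derive from one ester function. Going back to lactone 5 raises C7 to the carboxyl oxidation level and ties it to O5. The forward reaction is a hydride reduction that must spare the allylic chloride.

5 ⇒ 4 (C5–O and C2–Cl, the key disconnection). Removing the lactone oxygen from C5 and chlorine from C2 leaves the C2=C3–C4=C5 diene of acid 4. These two bonds are cut because they are the only stereodefining bonds not already present in a dihydrodiol. They are cis-1,4 across the future alkene, which is what a tethered palladium-mediated 1,4-oxidation delivers from carboxylate and chloride. The forward reaction must add oxygen at C5 and chlorine at C2 on the face of C7 and leave C3=C4.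

4 ⇒ 2 + 3 ⇒ 1. The ketal of 4 comes from cis-diol acid 2 and 2,2-dimethoxypropane 3, and 2 comes from benzoic acid 1 by enzymatic ipso,ortho cis-dihydroxylation. That step creates C1 and C6 as a single enantiomer and places the carboxyl carbon C7 on the face opposite the two oxygens. No carbon–carbon bond has to be made in the whole route.

## Alternatives that were turned down

Alternative 1: The ring is cut at C1–C6, giving the acyclic Z-configured keto-aldehyde A2. In the forward direction SmI2 with t-BuOH reduces the C6 aldehyde to a ketyl that adds to the C1 ketone, giving the cyclohexene cis-1,6-diol A1 with O7, O2 and O5 each under a different protecting group.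
- For: samarium pinacol closures of 1,6-dicarbonyls give cis-diols through a chelated transition state. No fermentation is needed. The oxygens of A1 are individually addressable, so the two benzoylations would be cleaner than in the chosen route; on this point the alternative is stronger.
- Against: A2 must be assembled with two stereocentres and a Z-alkene flanked by two allylic oxygens, and its α-silyloxy aldehyde can epimerise.
- Against: the C1 ketone is α,α′-dialkoxylated, and SmI2 readily expels α-alkoxy groups from ketyls.
- Against: the face on which the diol forms relative to C2 and C5 is not dictated by anything in A2.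
- Against: A1 carries oxygen at C2 on the face where chlorine is needed. Chlorination therefore requires net retention at a hindered allylic carbon, which means two inversions with SN2′ competition.
- Comparison: the route would be roughly twice as long. The chosen strategy instead takes C1 and C6 from one enzymatic step and sets C2 and C5 in one stereospecific step.

Alternative 2: The C2–Cl bond is traced back to the C1–C2 oxirane of vinyl epoxide A3, and the oxirane to the C1=C2 alkene of diene A4. In the forward direction VO(acac)2 and t-BuOOH epoxidise C1=C2 under direction of the free allylic C6 hydroxyl. Chloride opening at the allylic C2 with inversion would then give the trans chlorohydrin.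
- For: hydroxyl-directed vanadium epoxidation is highly reliable, and the SN2 opening sets the anti relationship of O1 and Cl by mechanism. The endgame is the shortest of all. On the C–Cl bond itself this alternative is at least as convincing as the chosen one.
- Against: A4 is a cyclohexadiene with a trans-5,6-dioxygen pattern, which no dioxygenase delivers directly. It needs an inversion at one carbinol of a dienediol that aromatises easily by loss of an allylic oxygen.
- Against: A3 is an arene-oxide-like vinyl epoxide, where ionisation and 1,4-opening at C4 compete with the wanted attack at C2.
- Comparison: the chosen strategy offers stable, protected intermediates after the first step and needs no inversion.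

Alternative 3: The C6–O bond is disconnected, leading back to the achiral para-quinol A6. In the forward direction the quinol hydroxyl and PhB(OH)2 form a boronate hemiester whose B–OH oxygen adds to one enantiotopic enone β-carbon under a chiral amine–thiourea catalyst, giving the cis-fused boronate A5.
- For: the route is catalytic and asymmetric from a cheap achiral precursor. It is scalable without microbiology, and it sets the C1/C6 cis-diol in one step.
- Against: A5 has only two of the four stereocentres, a ketone at C4, a methylene at C5 and the alkene at C2=C3. The endgame must α-oxygenate C5 trans to O6, reduce the ketone, and then transpose the allylic system so that chlorine lands on C2 with the right configuration. That is three further stereodefining operations.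
- Against: the enantiomeric purity depends on the catalyst, whereas the enzymatic diol is formed as one enantiomer.
- Comparison: it is stronger in accessibility of the starting material, but the chosen strategy is far shorter after the key step and controls all four centres.

Key step: step 3

Step 1
Reactants: 1 benzoic acid
Product: 2 (1S,6R)-1,6-dihydroxycyclohexa-2,4-diene-1-carboxylic acid (cis-diol; carboxyl on the face opposite both hydroxyls)
Conditions: Ralstonia eutropha B9 (whole cells, benzoate 1,2-dioxygenase), sodium benzoate feed, fructose, mineral salts medium, pH 7, air, 30 °C; then pH 3, EtOAc extraction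
Reagents that add atoms: dioxygen, O=O
Why: Enzymatic arene cis-dihydroxylation: the dioxygenase adds both oxygen atoms to the ipso and ortho carbons from one face, and the strain cannot dehydrogenate the diol, so it accumulates; the enzyme fixes C1 and C6 in one absolute sense.

Step 2
Reactants: 2 (1S,6R)-1,6-dihydroxycyclohexa-2,4-diene-1-carboxylic acid; 3 2,2-dimethoxypropane
Product: 4 (3aS,7aR)-2,2-dimethyl-3a,7a-dihydro-1,3-benzodioxole-3a-carboxylic acid (the O1,O6-isopropylidene ketal of 2)
Conditions: 2,2-dimethoxypropane, TsOH·H2O (cat.), acetone, 0 °C to rt
Reagents that add atoms: 2,2-dimethoxypropane 3, COC(C)(C)OC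
Why: Acid-catalysed transketalisation of a cis-1,2-diol to the cis-fused dioxolane; only a trace of acid and a short contact time are used because the dienediol aromatises by dehydration under stronger acid, and C1 and C6 are not touched.

Step 3
Reactants: 4 (3aS,7aR)-2,2-dimethyl-3a,7a-dihydro-1,3-benzodioxole-3a-carboxylic acid
Product: 5 chloro lactone acetonide (bridged five-membered lactone from C7 to O–C5, chlorine at C2 on the lactone face, C3=C4 alkene, O1,O6-isopropylidene; (1S,2R,5S,6R) in target locants)
Conditions: Pd(OAc)2 (5 mol %), p-benzoquinone (2 equiv, in portions), LiCl (4 equiv), acetone–AcOH (4:1), 20 °C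
Reagents that add atoms: lithium chloride, [Li+].[Cl-]
Why: Divalent palladium coordinates the C2=C3–C4=C5 diene on the face away from the carboxyl group, and the carboxylate oxygen adds to the terminus C5 from its own face (anti acyloxypalladation), giving a transient η3-allyl palladium species over C2–C4 with the metal on the ketal face. Chloride, kept in excess so that it and not acetate or a metal-bound carboxylate is the second nucleophile, attacks the allyl terminus C2 from outside, anti to the metal, and the zerovalent palladium released is reoxidised by p-benzoquinone. The closest known reaction type is the palladium-catalysed 1,4-chloroacyloxylation of cyclic 1,3-dienes with benzoquinone and LiCl, including the variant in which a tethered carboxylic acid closes a lactone. The five-membered lactone closes by 5-exo-trig attack of oxygen on C5 and bridges C1 and C5 of the carbocycle. C5 is set by the tether, because the carboxyl on C1 can reach C5 only on its own face, and C2 is set by the two successive anti events at palladium, which put chlorine on the same face as the new C5–O bond. The step needs oxygen attack at C5 and not C2, chloride and not acetate as second nucleophile, and chloride attack at C2 and not C4; the first is secured by the tether (attack at C2 would need a four-membered lactone), the second by the excess of LiCl, and the third by the acyloxy-bearing C5 next to C4, which in this reaction type sends the second nucleophile to the distal allyl terminus.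

Step 4
Reactants: 5 chloro lactone acetonide
Product: 6 diol acetonide, (1R,2R,5S,6R)-2-chloro-1-(hydroxymethyl)cyclohex-3-ene-1,5,6-triol as its O1,O6-isopropylidene ketal (free primary C7–OH and secondary C5–OH)
Conditions: LiBH4 (2 equiv), THF, 0 °C to rt; aq. NH4Cl
Reagents that add atoms: none
Why: Hydride reduction of an activated α-alkoxy γ-lactone to the diol; LiBH4 reduces lactones but should leave a hindered secondary allylic chloride and the ketal alone at this temperature, and no stereocentre is involved.

Step 5
Reactants: 6 diol acetonide; 7 benzoyl chloride
Product: 8 C7 monobenzoate (C7–OBz, free C5–OH, O1,O6-isopropylidene, C2–Cl)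
Conditions: BzCl (1.05 equiv), 2,4,6-collidine, CH2Cl2, −40 to 0 °C
Reagents that add atoms: benzoyl chloride 7, O=C(Cl)c1ccccc1
Why: Kinetically controlled acylation separates the primary C7 hydroxyl from the secondary allylic C5 hydroxyl, which is flanked by the ketal-bearing C6; one equivalent of acid chloride with a hindered pyridine base at low temperature is the usual way to stop at the primary ester.

Step 6
Reactants: 8 C7 monobenzoate
Product: 9 C5 triisopropylsilyl ether (C7–OBz, C5–OSi(i-Pr)3, O1,O6-isopropylidene, C2–Cl)
Conditions: TIPSOTf, 2,6-lutidine, CH2Cl2, −40 to 0 °C
Reagents that add atoms: triisopropylsilyl triflate, CC(C)[Si](C(C)C)(C(C)C)OS(=O)(=O)C(F)(F)F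
Why: A silyl triflate with a hindered base silylates the remaining secondary alcohol quickly at low temperature without affecting ketal, benzoate or allylic chloride; the triisopropylsilyl group is chosen because it should outlast the aqueous acid of the next step.

Step 7
Reactants: 9 C5 triisopropylsilyl ether
Product: 10 C1,C6-diol (C7–OBz, C5–OSi(i-Pr)3, free tertiary C1–OH and secondary C6–OH, C2–Cl)
Conditions: TFA–H2O (9:1), CH2Cl2, 0 °C
Reagents that add atoms: none
Why: Acid hydrolysis of the isopropylidene ketal; a secondary triisopropylsilyl ether, a benzoate and an allylic chloride flanked by oxygenated carbons (hence poorly ionising) are expected to tolerate cold aqueous trifluoroacetic acid, and the acidic medium keeps the freed C1 hydroxyl from displacing the anti chlorine.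

Step 8
Reactants: 10 C1,C6-diol; 7 benzoyl chloride
Product: 11 dibenzoate silyl ether (C7–OBz, C6–OBz, C5–OSi(i-Pr)3, free C1–OH, C2–Cl)
Conditions: BzCl, pyridine, DMAP (cat.), CH2Cl2, 0 °C to rt
Reagents that add atoms: benzoyl chloride 7, O=C(Cl)c1ccccc1
Why: DMAP-catalysed acylation of the secondary C6 hydroxyl; the tertiary C1 hydroxyl does not acylate under these conditions, and pyridine is too weak a base to close the chlorohydrin to an oxirane.

Step 9
Reactants: 11 dibenzoate silyl ether
Product: 12 [(1R,2R,5S,6R)-6-(benzoyloxy)-2-chloro-1,5-dihydroxycyclohex-3-en-1-yl]methyl benzoate (target)
Conditions: HF·pyridine, pyridine, THF, 0 °C to rt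
Reagents that add atoms: none
Why: Fluoride-mediated cleavage of the silyl ether in a buffered acidic medium, so that no alkoxide is formed and neither benzoate migration from O6 to O5 nor oxirane closure from O1 onto C2 can occur; all four stereocentres are left as set.

Compound list

1 | benzoic acid | OC(=O)c1ccccc1 | starting material
2 | (1S,6R)-1,6-dihydroxycyclohexa-2,4-diene-1-carboxylic acid | OC(=O)[C@]1(O)C=CC=C[C@H]1O | intermediate
3 | 2,2-dimethoxypropane | COC(C)(C)OC | starting material
4 | (3aS,7aR)-2,2-dimethyl-3a,7a-dihydro-1,3-benzodioxole-3a-carboxylic acid (acetonide of 2) | OC(=O)[C@]1(OC(C)(C)O2)C=CC=C[C@H]12 | intermediate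
5 | chloro lactone acetonide (lactone C7 to O5, Cl at C2, C3=C4) | O=C1O[C@H]2C=C[C@@H](Cl)[C@]1(OC(C)(C)O3)[C@@H]23 | intermediate
6 | diol acetonide (C7–OH, C5–OH) | OC[C@]1(OC(C)(C)O2)[C@H](Cl)C=C[C@H](O)[C@H]12 | intermediate
7 | benzoyl chloride | O=C(Cl)c1ccccc1 | starting material
8 | C7 monobenzoate acetonide | O=C(OC[C@]1(OC(C)(C)O2)[C@H](Cl)C=C[C@H](O)[C@H]12)c1ccccc1 | intermediate
9 | C7 benzoate, C5 triisopropylsilyl ether, acetonide | O=C(OC[C@]1(OC(C)(C)O2)[C@H](Cl)C=C[C@H](O[Si](C(C)C)(C(C)C)C(C)C)[C@H]12)c1ccccc1 | intermediate
10 | C7 benzoate, C5 triisopropylsilyl ether, C1,C6-diol | O=C(OC[C@]1(O)[C@H](Cl)C=C[C@H](O[Si](C(C)C)(C(C)C)C(C)C)[C@H]1O)c1ccccc1 | intermediate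
11 | C7,C6-dibenzoate, C5 triisopropylsilyl ether | O=C(OC[C@]1(O)[C@H](Cl)C=C[C@H](O[Si](C(C)C)(C(C)C)C(C)C)[C@H]1OC(=O)c1ccccc1)c1ccccc1 | intermediate
12 | [(1R,2R,5S,6R)-6-(benzoyloxy)-2-chloro-1,5-dihydroxycyclohex-3-en-1-yl]methyl benzoate | O=C(OC[C@]1(O)[C@H](Cl)C=C[C@H](O)[C@H]1OC(=O)c1ccccc1)c1ccccc1 | target

Total step count: 9. Longest linear sequence: 9 steps, from benzoic acid 1.

Steps least certain to work

Step 3 (key step). Three things can go wrong.
- Palladium must bind the diene on the face that carries the ketal. If that face is too shielded by the inward-pointing methyl group, the anti oxypalladation does not start. A carboxylate-bound metal on the upper face would instead lead to loss of the cis-1,4 relationship.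
- Chloride may enter at C4 instead of C2, because both allyl termini neighbour an oxygenated carbon and C2 is next to the quaternary C1.
- The electron-rich diene may be consumed by cycloaddition with the quinone or by decarboxylative aromatisation before it is oxidised productively.

Fallback, setting out from 4 and returning at 5: the C4=C5 alkene, the one remote from the quaternary carbon, is dihydroxylated with OsO4 (cat.) and N-methylmorpholine N-oxide on the face opposite the ketal, to give the cis-4,5-diol acid F1. Its C5 hydroxyl is lactonised onto C7 under mild acid catalysis to give hydroxy lactone F2, which keeps a free allylic C4 hydroxyl on the upper face. Thionyl chloride in ether without base then converts this alcohol through its chlorosulfite by SNi′, delivering chlorine to C2 on the same face with shift of the alkene to C3=C4. This gives 5 by oxidation and substitution chemistry that needs no metal on the hindered face.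

Step 5. Discrimination between the two hydroxyls may be poor, since the primary C7 hydroxyl is neopentyl-like and the C5 hydroxyl is allylic. Over-acylation or acylation at C5 would then lower the throughput. Fallback, setting out from 5 and returning at 9: the lactone is opened with K2CO3 in methanol to the hydroxy methyl ester F3, in which only O5 is free. This is silylated with triisopropylsilyl triflate to silyl ether ester F4. The ester is reduced with i-Bu2AlH to the primary alcohol F5, which is benzoylated with 7 to give 9. The two oxygens are thus distinguished by the order in which they are released and not by relative rates.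

Step 7. The ketal is deactivated by the electron-withdrawing groups around it, and acid strong enough to cleave it may also start to cleave the silyl ether or promote acyl shift. Fallback, setting out from 8 and returning at 10: the ketal of 8 is hydrolysed before any silyl group is present, giving triol F6. The least hindered, allylic C5 hydroxyl of this triol is then silylated selectively with triisopropylsilyl chloride and imidazole, the C6 hydroxyl being flanked by the quaternary C1 and the C1 hydroxyl being tertiary. This gives 10 without exposing a silyl ether to acid.

Step 9. Cleavage of the hindered silyl ether may be slow. Any drift to basic conditions would allow benzoate migration from O6 to O5 or closure of the chlorohydrin. Fallback, setting out from 8 and returning at 12: O5 is protected as an ester that is removed without fluoride. Compound 8 is esterified with levulinic acid (carbodiimide, DMAP) to levulinate F7, and the ketal is hydrolysed to diol levulinate F8. The C6 hydroxyl is benzoylated with 7 to dibenzoate levulinate F9, and the levulinoyl group is removed with hydrazine acetate in pyridine–acetic acid, which leaves benzoates untouched and gives 12.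

Further compounds

F1 | step 3 | cis-4,5-diol acid (C4–OH and C5–OH on the upper face, C2=C3, O1,O6-isopropylidene) | OC(=O)[C@]1(OC(C)(C)O2)C=C[C@H](O)[C@H](O)[C@H]12
F2 | step 3 | hydroxy lactone (lactone C7 to O5, C4–OH on the upper face, C2=C3, O1,O6-isopropylidene) | O=C1O[C@H]2[C@@H](O)C=C[C@]1(OC(C)(C)O3)[C@@H]23
F3 | step 5 | hydroxy methyl ester (C7 methyl ester, free C5–OH, C2–Cl, acetonide) | COC(=O)[C@]1(OC(C)(C)O2)[C@H](Cl)C=C[C@H](O)[C@H]12
F4 | step 5 | silyl ether ester (C7 methyl ester, C5 triisopropylsilyl ether, acetonide) | COC(=O)[C@]1(OC(C)(C)O2)[C@H](Cl)C=C[C@H](O[Si](C(C)C)(C(C)C)C(C)C)[C@H]12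
F5 | step 5 | primary alcohol (C7–OH, C5 triisopropylsilyl ether, acetonide) | OC[C@]1(OC(C)(C)O2)[C@H](Cl)C=C[C@H](O[Si](C(C)C)(C(C)C)C(C)C)[C@H]12
F6 | step 7 | triol (C7 benzoate, free C1, C5 and C6 hydroxyls) | O=C(OC[C@]1(O)[C@H](Cl)C=C[C@H](O)[C@H]1O)c1ccccc1
F7 | step 9 | levulinate (C7 benzoate, C5 levulinate, acetonide) | O=C(OC[C@]1(OC(C)(C)O2)[C@H](Cl)C=C[C@H](OC(=O)CCC(C)=O)[C@H]12)c1ccccc1
F8 | step 9 | diol levulinate (C7 benzoate, C5 levulinate, free C1 and C6 hydroxyls) | O=C(OC[C@]1(O)[C@H](Cl)C=C[C@H](OC(=O)CCC(C)=O)[C@H]1O)c1ccccc1
F9 | step 9 | dibenzoate levulinate (C7 and C6 benzoates, C5 levulinate) | O=C(OC[C@]1(O)[C@H](Cl)C=C[C@H](OC(=O)CCC(C)=O)[C@H]1OC(=O)c1ccccc1)c1ccccc1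
A1 | alternative 1 | cyclohexene cis-1,6-diol with C7 TBS, C2 PMB and C5 TIPS ethers | CC(C)(C)[Si](C)(C)OC[C@]1(O)[C@H](OCc2ccc(OC)cc2)C=C[C@H](O[Si](C(C)C)(C(C)C)C(C)C)[C@H]1O
A2 | alternative 1 | Z-configured acyclic keto-aldehyde (C1 ketone, C6 aldehyde) | CC(C)(C)[Si](C)(C)OCC(=O)[C@H](OCc1ccc(OC)cc1)/C=C\[C@H](O[Si](C(C)C)(C(C)C)C(C)C)C=O
A3 | alternative 2 | vinyl epoxide with free C6 hydroxyl and C5 silyl ether | O=C(OC[C@]12O[C@H]1C=C[C@H](O[Si](C)(C)C(C)(C)C)[C@H]2O)c1ccccc1
A4 | alternative 2 | diene with trans-5,6-dioxygen pattern (C1=C2, C3=C4, free C6 hydroxyl, C5 silyl ether) | O=C(OCC1=CC=C[C@H](O[Si](C)(C)C(C)(C)C)[C@H]1O)c1ccccc1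
A5 | alternative 3 | cis-fused phenylboronate of the 4,5-dihydroxycyclohex-2-enone | O=C1C[C@H]2OB(c3ccccc3)O[C@@]2(CO[Si](c2ccccc2)(c2ccccc2)C(C)(C)C)C=C1
A6 | alternative 3 | para-quinol, 4-hydroxy-4-(silyloxymethyl)cyclohexa-2,5-dienone | O=C1C=CC(O)(CO[Si](c2ccccc2)(c2ccccc2)C(C)(C)C)C=C1
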